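# Proposed synthesis of CNP0234761.1: (2S,3R,4S)-4-(3-hydroxy-4-methoxybenzoyl)-2-(3-hydroxy-4-methoxyphenyl)-3-(hydroxymethyl)tetrahydrofuran

Ring numbering used throughout: O1, C2 (aryl), C3 (one-carbon arm), C4 (aroyl), C5 (CH2). Compound numbers refer to the list after the steps.

## Analysis of the target

The target is a single tetrahydrofuran ring (O1, C2–C5) flanked by two isovanillyl arenes. C2 carries a 3-hydroxy-4-methoxyphenyl group, C3 a hydroxymethyl group, C4 a 3-hydroxy-4-methoxybenzoyl group, and C5 is an unsubstituted methylene. The three contiguous stereocentres are (2S,3R,4S), with each substituent trans to its neighbour (2,3-trans, 3,4-trans), which is the thermodynamically preferred arrangement. C4 lies α to the aryl ketone and can be corrected by enolisation; C2 and C3 cannot, so the absolute configuration must be brought in at C2 and relayed to C3 in a bond-forming step. The sensitive points are four. The C2–O1 bond is a p-methoxybenzylic ether that ionises in acid and can be hydrogenolysed. The aryl ketone must survive every reduction. The array O1–C5–C4–C=O is a β-alkoxy ketone that can open by β-elimination. The two phenols are free. The difficulty is therefore three differently oxidised substituents on adjacent ring carbons, set with relative and absolute control and without harsh acid or base late in the route. The feature exploited is that the aroyl-bearing C4 is flanked by the O1–C5 bond and the C3–C4 bond. C4, C5 and the aroyl group then map onto an aryl ethynyl ketone, and O1, C2, C3 and the C3 arm map onto a γ-hydroxy nitroalkene whose nitromethyl group stands in for CH2OH.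

## Retrosynthetic reasoning

**16 ⇒ 15 ⇒ 14 (no skeletal bond cut).** Target 16 is traced to its C4 epimer 15, and 15 to the 4-aroyl-2,3-dihydrofuran 14, in which C4=C5 is a double bond and both phenols are benzyl ethers. This removes C4 from the list of centres that must be controlled in a C–C bond-forming step. The forward reactions must saturate C4=C5 and remove two benzyl groups without touching the aryl ketone or the C2–O1 bond, then bring C4 to the all-trans arrangement with base.

**14 ⇒ 13 ⇒ 11 (functional-group change at the C3 arm).** The hydroxymethyl carbon is traced through carboxylic acid 13 to the nitromethyl group of 11. The acid level is chosen rather than the aldehyde. In a 3-formyl-2,3-dihydrofuran of this type O1 is a vinylogous carboxylate β to the formyl group and would leave by E1cB elimination; a carboxylic acid is not exposed to this. The forward reactions must oxidise CH2NO2 to CO2H under weakly acidic conditions and reduce CO2H in the presence of the ketone, which is protected at this stage by being part of a vinylogous ester.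

**11 ⇒ 7 + 10 (O1–C5 and C3–C4 cut).** These two bonds flank C4, and cutting both divides the ring into a two-carbon electrophile–nucleophile unit (ynone 10: C5 electrophilic, C4 nucleophilic after O-addition) and a three-atom nucleophile–electrophile unit (hydroxy nitroalkene 7: O1 nucleophilic, C3 electrophilic). The cut is convergent, both halves derive from one aldehyde, the aroyl group arrives at its final oxidation level, and the nitro group both activates C3 and masks the C3 arm. The forward reaction must form O1–C5 before C3–C4, close the ring 5-exo-trig, and set C3 trans to the C2 aryl group.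

**10 ⇒ 9 ⇒ 1 + 8.** The ynone comes from aldehyde 1 by addition of ethynylmagnesium bromide 8 and oxidation of the propargylic alcohol 9.

**7 ⇒ 6 ⇒ 5 ⇒ 4 ⇒ 3 ⇒ 1 + 2.** The C–N bond at the alkene terminus is cut (radical nitration of a terminal alkene), with the carbinol oxygen silylated during that step (5, 6). The (S)-carbinol 4 is obtained by enzymatic resolution of racemic 3, made from 1 and vinylmagnesium bromide 2. Resolution is preferred to oxidation and enantioselective reduction. An aryl vinyl ketone offers a reducing catalyst two sp2 substituents of similar size and polymerises readily, whereas lipase acylation leaves exactly the needed (S)-alcohol.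

## Alternatives that were turned down

**Alternative 1:** The C3–C4 bond is cut as a radical bond. An epoxy propargyl ether A2 would be treated with Cp2TiCl (trivalent titanium). Homolytic opening of the terminal epoxide gives a radical at C3 that closes 5-exo-dig onto the aryl alkyne, giving the 2,3-trans 4-benzylidene tetrahydrofuran A1.
- For: the C3 hydroxymethyl group emerges from the epoxide at its final oxidation level, so no nitro group needs converting (better than the chosen route on this point), and such closures are trans-selective at C2/C3.
- Against: the carbon that must become the ketone arrives as a benzylidene CH. Converting it needs hydroboration with boron at the benzylic carbon, alcohol oxidation and then C4 equilibration, with the primary alcohol protected meanwhile. The titanium reagent is stoichiometric. A2 needs a stereodefined epoxide of an electron-rich aryl vinyl carbinol, O-propargylation and a Sonogashira coupling.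
- Comparison: more steps after the key step than in the chosen route, where C4 already carries the aroyl group.

**Alternative 2:** The O1–C2 bond is formed last by Cloke–Wilson rearrangement. A 2-aryl-3-(silyloxymethyl)cyclopropane-1-carbaldehyde A4 would be activated by a Lewis acid such as Sc(OTf)3. The bond between the aryl-bearing and formyl-bearing carbons breaks, the aldehyde oxygen bonds to the benzylic carbon, and the 2,3-trans 2,3-dihydrofuran A3 results.
- For: mild, atom-economical, and it leads to the same ring type as the chosen key step without new method development.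
- Against: A3 has no substituent on C4, so the C4–aroyl bond must be added later by acylating the enol ether with an electron-rich aroyl chloride, a slow reaction that liberates acid beside a p-methoxybenzylic ether. The ring opening passes through a benzylic cation, so C2 is set only relative to C3. The absolute configuration must then come from an enantioselective synthesis of a cyclopropane with three different vicinal substituents.
- Comparison: the chosen annulation reaches the same dihydrofuran type with the aroyl group already on C4 and with C2 taken from a resolved alcohol.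

Key step: step 8

## Route

Remark on the chemistry: aldehyde 1 is taken as a purchasable compound; if it has to be made, O-benzylation of isovanillin (BnBr, K2CO3, DMF) adds one step.

**Step 1**
Reactants: 1 3-(benzyloxy)-4-methoxybenzaldehyde; 2 vinylmagnesium bromide
Product: 3 rac-1-[3-(benzyloxy)-4-methoxyphenyl]prop-2-en-1-ol
Conditions: THF, −78 → 0 °C; aq. NH4Cl
Reagents that add atoms: none
Why: Grignard addition to a non-enolisable aryl aldehyde; the carbinol centre is formed racemic on purpose and resolved in step 2. A buffered quench is used because the electron-rich allylic benzylic alcohol rearranges under acid.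

**Step 2**
Reactants: 3 rac-1-[3-(benzyloxy)-4-methoxyphenyl]prop-2-en-1-ol
Product: 4 (S)-1-[3-(benzyloxy)-4-methoxyphenyl]prop-2-en-1-ol
Conditions: immobilised Burkholderia cepacia lipase (or Candida antarctica lipase B), vinyl acetate, MTBE, 30 °C, stopped just beyond half conversion
Reagents that add atoms: none
Why: Lipase-catalysed kinetic resolution by irreversible acyl transfer; by the empirical rule for secondary alcohols the enzyme acylates the enantiomer with aryl in its large pocket and vinyl in its medium pocket, which is the (R)-alcohol. The (S)-alcohol 4 should therefore remain, its enantiomeric purity rising as conversion passes one half; the (R)-acetate is removed by chromatography.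

**Step 3**
Reactants: 4 (S)-1-[3-(benzyloxy)-4-methoxyphenyl]prop-2-en-1-ol
Product: 5 (S)-{1-[3-(benzyloxy)-4-methoxyphenyl]prop-2-en-1-yl}oxy(tert-butyl)dimethylsilane
Conditions: TBSCl, imidazole, DMF, rt
Reagents that add atoms: tert-butyldimethylsilyl chloride, CC(C)(C)[Si](C)(C)Cl
Why: Standard silylation of a secondary alcohol; the silyl ether keeps the carbinol from being oxidised to the enone or otherwise taking part in the radical nitration.

**Step 4**
Reactants: 5 (S)-{1-[3-(benzyloxy)-4-methoxyphenyl]prop-2-en-1-yl}oxy(tert-butyl)dimethylsilane
Product: 6 (S,E)-{1-[3-(benzyloxy)-4-methoxyphenyl]-3-nitroprop-2-en-1-yl}oxy(tert-butyl)dimethylsilane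
Conditions: AgNO2, TEMPO, 4 Å MS, DCE, 70 °C
Reagents that add atoms: silver nitrite (AgNO2), [Ag+].[O-]N=O
Why: Radical nitration of a terminal alkene: NO2 radical from AgNO2 adds to the CH2 terminus, TEMPO intercepts the secondary radical, and loss of TEMPO–H across the acidic C–H next to the nitro group should give the conjugated (E)-nitroalkene. The stereocentre is not touched.

**Step 5**
Reactants: 6 (S,E)-{1-[3-(benzyloxy)-4-methoxyphenyl]-3-nitroprop-2-en-1-yl}oxy(tert-butyl)dimethylsilane
Product: 7 (S,E)-1-[3-(benzyloxy)-4-methoxyphenyl]-3-nitroprop-2-en-1-ol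
Conditions: aq. HF (48%), MeCN, 0 °C
Reagents that add atoms: none
Why: Acidic cleavage of the secondary silyl ether avoids fluoride salts and amine bases, which would add to the nitroalkene or move the double bond out of conjugation through the γ-hydrogen. The electron-poor nitrovinyl group disfavours ionisation of the benzylic C–O bond, so the configuration should hold at 0 °C.

**Step 6**
Reactants: 1 3-(benzyloxy)-4-methoxybenzaldehyde; 8 ethynylmagnesium bromide
Product: 9 rac-1-[3-(benzyloxy)-4-methoxyphenyl]prop-2-yn-1-ol
Conditions: THF, 0 °C; aq. NH4Cl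
Reagents that add atoms: none
Why: Grignard addition of the acetylide to the aldehyde; the carbinol centre is of no consequence because it is oxidised in step 7.

**Step 7**
Reactants: 9 rac-1-[3-(benzyloxy)-4-methoxyphenyl]prop-2-yn-1-ol
Product: 10 1-[3-(benzyloxy)-4-methoxyphenyl]prop-2-yn-1-one
Conditions: MnO2 (activated), CH2Cl2, rt
Reagents that add atoms: none
Why: MnO2 oxidises the benzylic propargylic alcohol selectively under neutral conditions and leaves the terminal alkyne and the ethers alone. The ynone is used soon after filtration because terminal ynones polymerise on storage.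

**Step 8**
Reactants: 7 (S,E)-1-[3-(benzyloxy)-4-methoxyphenyl]-3-nitroprop-2-en-1-ol; 10 1-[3-(benzyloxy)-4-methoxyphenyl]prop-2-yn-1-one
Product: 11 [(2S,3R)-2-[3-(benzyloxy)-4-methoxyphenyl]-3-(nitromethyl)-2,3-dihydrofuran-4-yl][3-(benzyloxy)-4-methoxyphenyl]methanone
Conditions: DABCO (10 mol%), CH2Cl2, −20 → 0 °C; 10 in excess (1.5 equiv), DABCO added last
Reagents that add atoms: none
Why: Proposed new method: DABCO adds to the terminus of ynone 10 to give a β-ammonium allenolate that deprotonates the hydroxyl of 7; the alkoxide, formed as an ion pair with the β-ammonium enone, makes the O1–C5 bond by adding to that cation or to a second molecule of 10, and the carbanion so generated at C4 attacks the tethered nitroalkene at C3 before it is protonated, after which loss of DABCO where required and protonation of the nitronate should give 11. The closest known reaction type is the amine-catalysed oxa-Michael–Michael annulation of ynones and propiolates with 2-(2-nitrovinyl)phenols to 4H-chromenes; here a benzylic aliphatic alkoxide and a five-membered ring replace a phenoxide and a six-membered ring. The dihydrofuran closes by a 5-exo-trig Michael addition of C4 to C3, with the nitronate carbon outside the ring. The new stereocentre C3 is controlled by C2: in the envelope transition state the aryl group sits pseudo-equatorial and turned away from the nitroalkene carbon rather than eclipsing it, which places CH2NO2 trans to the aryl group, and since neither C2–H nor C3–H is acidic in 11 this kinetic result is retained. The step needs O-addition to the ynone rather than to a nitroalkene, which the higher electrophilicity and excess of the ynone and the ion-pair delivery should secure. It needs C–C closure to outrun protonation of C4, which the aprotic medium and the intramolecular, strongly electrophilic nitroalkene should secure. It also needs the γ-C–H of 7 (benzylic, carbinol and vinylogous to the nitro group) to stay untouched, which is why a weakly basic, mainly nucleophilic amine is used in catalytic amount at low temperature and added last to an excess of the ynone.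

**Step 9**
Reactants: 11 [(2S,3R)-2-[3-(benzyloxy)-4-methoxyphenyl]-3-(nitromethyl)-2,3-dihydrofuran-4-yl][3-(benzyloxy)-4-methoxyphenyl]methanone
Product: 13 (2S,3S)-4-[3-(benzyloxy)-4-methoxybenzoyl]-2-[3-(benzyloxy)-4-methoxyphenyl]-2,3-dihydrofuran-3-carboxylic acid, via nitrolic acid 12 (not isolated)
Conditions: NaNO2, AcOH, DMSO, 35 °C
Reagents that add atoms: sodium nitrite (NaNO2), [Na+].[O-]N=O; water, O
Why: Nef-type oxidation of a primary nitroalkane to the carboxylic acid: C-nitrosation of the aci-nitro tautomer gives nitrolic acid 12, which loses nitrous acid to a nitrile oxide that nitrite and water convert into the acid. The weakly acidic medium should leave the benzylic C2–O1 bond and the vinylogous ester intact, and the acid level is chosen over the aldehyde because a 3-formyl group would expel O1 by β-elimination. C2 and C3 are not involved (the descriptor at C3 changes only because of priorities).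

**Step 10**
Reactants: 13 (2S,3S)-4-[3-(benzyloxy)-4-methoxybenzoyl]-2-[3-(benzyloxy)-4-methoxyphenyl]-2,3-dihydrofuran-3-carboxylic acid
Product: 14 [(2S,3R)-2-[3-(benzyloxy)-4-methoxyphenyl]-3-(hydroxymethyl)-2,3-dihydrofuran-4-yl][3-(benzyloxy)-4-methoxyphenyl]methanone
Conditions: BH3·THF, THF, 0 °C; aqueous work-up
Reagents that add atoms: none
Why: Borane reduces a carboxylic acid through its acyloxyborane far faster than a ketone, and the C4 ketone is further deactivated as a vinylogous ester. No base is present, so neither C3 nor the C2–O1 bond is at risk.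

**Step 11**
Reactants: 14 [(2S,3R)-2-[3-(benzyloxy)-4-methoxyphenyl]-3-(hydroxymethyl)-2,3-dihydrofuran-4-yl][3-(benzyloxy)-4-methoxyphenyl]methanone
Product: 15 (3-hydroxy-4-methoxyphenyl)[(2S,3R,4R)-2-(3-hydroxy-4-methoxyphenyl)-3-(hydroxymethyl)tetrahydrofuran-4-yl]methanone
Conditions: H2 (1 atm), Pd/C, EtOAc–EtOH, rt
Reagents that add atoms: none
Why: Heterogeneous hydrogenation saturates the C4=C5 bond of the vinylogous ester and hydrogenolyses both aryl benzyl ethers; at 1 atm in a neutral solvent the p-methoxyaryl ketone and the cyclic benzylic C2–O1 bond should react much more slowly, and the reaction is stopped once three equivalents of hydrogen are taken up. Hydrogen is expected to arrive mainly on the face of C4=C5 opposite the adjacent C3 hydroxymethyl group, making the 3,4-cis compound 15 the main product; material reduced from the other face is already 16, so the crude mixture is taken on.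

**Step 12**
Reactants: 15 (3-hydroxy-4-methoxyphenyl)[(2S,3R,4R)-2-(3-hydroxy-4-methoxyphenyl)-3-(hydroxymethyl)tetrahydrofuran-4-yl]methanone
Product: 16 (3-hydroxy-4-methoxyphenyl)[(2S,3R,4S)-2-(3-hydroxy-4-methoxyphenyl)-3-(hydroxymethyl)tetrahydrofuran-4-yl]methanone (target)
Conditions: K2CO3, MeOH, rt; aq. NH4Cl
Reagents that add atoms: none
Why: Reversible enolisation of the aryl ketone epimerises C4 alone, and the all-trans isomer 16 is the thermodynamic product. Ring opening by retro-oxa-Michael reaction is the reverse of a 5-endo-trig closure and should be slow because the C5–O1 bond lies near the nodal plane of the exocyclic enolate; the phenoxides are meta to the benzylic positions and cannot form quinone methides.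

## Compound list

1 | 3-(benzyloxy)-4-methoxybenzaldehyde | COc1ccc(C=O)cc1OCc1ccccc1 | starting material
2 | vinylmagnesium bromide | C=C[Mg]Br | starting material
3 | rac-1-[3-(benzyloxy)-4-methoxyphenyl]prop-2-en-1-ol | C=CC(O)c1ccc(OC)c(OCc2ccccc2)c1 | intermediate
4 | (S)-1-[3-(benzyloxy)-4-methoxyphenyl]prop-2-en-1-ol | O[C@H](c1ccc(OC)c(OCc2ccccc2)c1)C=C | intermediate
5 | (S)-{1-[3-(benzyloxy)-4-methoxyphenyl]prop-2-en-1-yl}oxy(tert-butyl)dimethylsilane | CC(C)(C)[Si](C)(C)O[C@H](c1ccc(OC)c(OCc2ccccc2)c1)C=C | intermediate
6 | (S,E)-{1-[3-(benzyloxy)-4-methoxyphenyl]-3-nitroprop-2-en-1-yl}oxy(tert-butyl)dimethylsilane | CC(C)(C)[Si](C)(C)O[C@H](c1ccc(OC)c(OCc2ccccc2)c1)/C=C/[N+](=O)[O-] | intermediate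
7 | (S,E)-1-[3-(benzyloxy)-4-methoxyphenyl]-3-nitroprop-2-en-1-ol | O[C@H](c1ccc(OC)c(OCc2ccccc2)c1)/C=C/[N+](=O)[O-] | intermediate
8 | ethynylmagnesium bromide | C#C[Mg]Br | starting material
9 | rac-1-[3-(benzyloxy)-4-methoxyphenyl]prop-2-yn-1-ol | C#CC(O)c1ccc(OC)c(OCc2ccccc2)c1 | intermediate
10 | 1-[3-(benzyloxy)-4-methoxyphenyl]prop-2-yn-1-one | C#CC(=O)c1ccc(OC)c(OCc2ccccc2)c1 | intermediate
11 | [(2S,3R)-2-[3-(benzyloxy)-4-methoxyphenyl]-3-(nitromethyl)-2,3-dihydrofuran-4-yl][3-(benzyloxy)-4-methoxyphenyl]methanone | O1[C@H](c2ccc(OC)c(OCc3ccccc3)c2)[C@@H](C[N+](=O)[O-])C(C(=O)c2ccc(OC)c(OCc3ccccc3)c2)=C1 | intermediate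
12 | nitrolic acid: [(2S,3R)-2-[3-(benzyloxy)-4-methoxyphenyl]-3-[(hydroxyimino)(nitro)methyl]-2,3-dihydrofuran-4-yl][3-(benzyloxy)-4-methoxyphenyl]methanone | O1[C@H](c2ccc(OC)c(OCc3ccccc3)c2)[C@@H](C(=NO)[N+](=O)[O-])C(C(=O)c2ccc(OC)c(OCc3ccccc3)c2)=C1 | intermediate
13 | (2S,3S)-4-[3-(benzyloxy)-4-methoxybenzoyl]-2-[3-(benzyloxy)-4-methoxyphenyl]-2,3-dihydrofuran-3-carboxylic acid | O1[C@H](c2ccc(OC)c(OCc3ccccc3)c2)[C@@H](C(=O)O)C(C(=O)c2ccc(OC)c(OCc3ccccc3)c2)=C1 | intermediate
14 | [(2S,3R)-2-[3-(benzyloxy)-4-methoxyphenyl]-3-(hydroxymethyl)-2,3-dihydrofuran-4-yl][3-(benzyloxy)-4-methoxyphenyl]methanone | O1[C@H](c2ccc(OC)c(OCc3ccccc3)c2)[C@@H](CO)C(C(=O)c2ccc(OC)c(OCc3ccccc3)c2)=C1 | intermediate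
15 | (3-hydroxy-4-methoxyphenyl)[(2S,3R,4R)-2-(3-hydroxy-4-methoxyphenyl)-3-(hydroxymethyl)tetrahydrofuran-4-yl]methanone (3,4-cis) | COc1ccc(C(=O)[C@H]2CO[C@H](c3ccc(OC)c(O)c3)[C@H]2CO)cc1O | intermediate
16 | (3-hydroxy-4-methoxyphenyl)[(2S,3R,4S)-2-(3-hydroxy-4-methoxyphenyl)-3-(hydroxymethyl)tetrahydrofuran-4-yl]methanone | COc1ccc(C(=O)[C@@H]2CO[C@H](c3ccc(OC)c(O)c3)[C@H]2CO)cc1O | target

## Step count and uncertain steps

Total step count: 12. Longest linear sequence: 10 steps (steps 1–5, then 8–12); the ynone branch (steps 6 and 7) joins at step 8.

**Step 8 (key step, new method).** Most likely failure: the amine removes the γ-hydrogen of 7 and the nitroalkene isomerises to a β-nitro ketone (loss of substrate and of the stereocentre). Alternatively the C4 carbanion is protonated before ring closure, leaving an open-chain β-alkoxy enone that no longer cyclises.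

Fallback, from 7 (with racemic 3 as the source of the partner), returning at 16: the ynone is replaced by the vinyl ketone, so that O–C5 bond formation leaves an ordinary ketone enolate whose intramolecular Michael addition to a nitroalkene is standard chemistry.
- MnO2 oxidation of 3 gives 1-[3-(benzyloxy)-4-methoxyphenyl]prop-2-en-1-one F1, used at once.
- Conjugate addition of the hydroxyl of 7 to F1 (catalytic base at low temperature, or acid catalysis if base causes isomerisation) gives the β-alkoxy ketone F2.
- Base-mediated 5-exo-trig Michael closure of F2, with the same trans preference at C3 and with C4 equilibrating to trans, gives the saturated nitro tetrahydrofuran F3.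
- F3 is then carried through the same functional-group steps: NaNO2/AcOH/DMSO to the acid F4, borane reduction at low temperature to the all-trans alcohol F5, and hydrogenolysis (H2, Pd/C) of the benzyl ethers to 16.
- The price is that the ketone is no longer masked as a vinylogous ester during the borane step.

**Step 4.** Most likely failure: competing reaction of NO2 radical or the oxoammonium species at the electron-rich arene or at the doubly activated benzylic C–H, giving low conversion to the nitroalkene.

Fallback, from 5, returning at 6: build the nitroalkene by a Henry reaction.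
- Oxidative cleavage of the vinyl group (OsO4 cat., NaIO4, 2,6-lutidine) gives (R)-2-[3-(benzyloxy)-4-methoxyphenyl]-2-[(tert-butyldimethylsilyl)oxy]acetaldehyde F6 (same spatial arrangement; the descriptor changes with priorities).
- Addition of nitromethane (catalytic Et3N, 0 °C) gives the β-nitro alcohol F7 as a mixture at the new carbinol.
- Dehydration through the mesylate (MsCl, Et3N, −20 °C) gives 6.
- The weak point is the configurational stability of the α-aryl aldehyde, which must be kept cold and used promptly.

**Step 9.** Most likely failure: side reactions of the nitrile oxide intermediate (dimerisation) or slow acid-promoted opening of the benzylic vinylogous ester during the long reaction time.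

Fallback, from 11, returning at 14: pass through the aldehyde oxidation level.
- The nitronate of 11 (NaOMe, MeOH, −40 °C) is treated with buffered aqueous TiCl3 (trivalent titanium) and NH4OAc, a reductive Nef reaction, to give (2S,3S)-4-[3-(benzyloxy)-4-methoxybenzoyl]-2-[3-(benzyloxy)-4-methoxyphenyl]-2,3-dihydrofuran-3-carbaldehyde F8.
- Crude F8 is reduced at once with NaBH4 at −78 °C to 14.
- F8 is prone to β-elimination of O1, so it must see no base and no chromatography.

**Step 11.** Most likely failure: hydrogenolysis of the C2–O1 bond while it is still a benzylic vinylogous ester (before C4=C5 is saturated), or over-reduction of the aryl ketone while the last benzyl group is removed.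

Fallback, from 14, returning at 15: separate the two reductions.
- Only C4=C5 is hydrogenated over Pd/C poisoned with Ph2S (H2 1 atm, EtOAc), a catalyst system that leaves benzyl ethers, benzylic esters and aryl ketones untouched. This gives the saturated bis(benzyl ether) [(2S,3R,4R)-2-[3-(benzyloxy)-4-methoxyphenyl]-3-(hydroxymethyl)tetrahydrofuran-4-yl][3-(benzyloxy)-4-methoxyphenyl]methanone F9.
- The benzyl groups are then removed from what is now an ordinary 2-aryltetrahydrofuran by transfer hydrogenolysis (Pd(OH)2/C, cyclohexa-1,4-diene, EtOH) to give 15.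

## Further compounds

F1 | step 8 | 1-[3-(benzyloxy)-4-methoxyphenyl]prop-2-en-1-one | C=CC(=O)c1ccc(OC)c(OCc2ccccc2)c1
F2 | step 8 | (S,E)-1-[3-(benzyloxy)-4-methoxyphenyl]-3-({1-[3-(benzyloxy)-4-methoxyphenyl]-3-nitroprop-2-en-1-yl}oxy)propan-1-one | O=C(CCO[C@H](c1ccc(OC)c(OCc2ccccc2)c1)/C=C/[N+](=O)[O-])c1ccc(OC)c(OCc2ccccc2)c1
F3 | step 8 | [(2S,3R,4S)-2-[3-(benzyloxy)-4-methoxyphenyl]-3-(nitromethyl)tetrahydrofuran-4-yl][3-(benzyloxy)-4-methoxyphenyl]methanone | COc1ccc(C(=O)[C@@H]2CO[C@H](c3ccc(OC)c(OCc4ccccc4)c3)[C@H]2C[N+](=O)[O-])cc1OCc1ccccc1
F4 | step 8 | (2S,3S,4S)-4-[3-(benzyloxy)-4-methoxybenzoyl]-2-[3-(benzyloxy)-4-methoxyphenyl]tetrahydrofuran-3-carboxylic acid | COc1ccc(C(=O)[C@@H]2CO[C@H](c3ccc(OC)c(OCc4ccccc4)c3)[C@H]2C(=O)O)cc1OCc1ccccc1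
F5 | step 8 | [(2S,3R,4S)-2-[3-(benzyloxy)-4-methoxyphenyl]-3-(hydroxymethyl)tetrahydrofuran-4-yl][3-(benzyloxy)-4-methoxyphenyl]methanone | COc1ccc(C(=O)[C@@H]2CO[C@H](c3ccc(OC)c(OCc4ccccc4)c3)[C@H]2CO)cc1OCc1ccccc1
F6 | step 4 | (R)-2-[3-(benzyloxy)-4-methoxyphenyl]-2-[(tert-butyldimethylsilyl)oxy]acetaldehyde | CC(C)(C)[Si](C)(C)O[C@H](c1ccc(OC)c(OCc2ccccc2)c1)C=O
F7 | step 4 | (1R)-1-[3-(benzyloxy)-4-methoxyphenyl]-1-[(tert-butyldimethylsilyl)oxy]-3-nitropropan-2-ol (both C2 epimers) | CC(C)(C)[Si](C)(C)O[C@H](c1ccc(OC)c(OCc2ccccc2)c1)C(O)C[N+](=O)[O-]
F8 | step 9 | (2S,3S)-4-[3-(benzyloxy)-4-methoxybenzoyl]-2-[3-(benzyloxy)-4-methoxyphenyl]-2,3-dihydrofuran-3-carbaldehyde | O1[C@H](c2ccc(OC)c(OCc3ccccc3)c2)[C@@H](C=O)C(C(=O)c2ccc(OC)c(OCc3ccccc3)c2)=C1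
F9 | step 11 | [(2S,3R,4R)-2-[3-(benzyloxy)-4-methoxyphenyl]-3-(hydroxymethyl)tetrahydrofuran-4-yl][3-(benzyloxy)-4-methoxyphenyl]methanone | COc1ccc(C(=O)[C@H]2CO[C@H](c3ccc(OC)c(OCc4ccccc4)c3)[C@H]2CO)cc1OCc1ccccc1
A1 | alternative 1 | 2,3-trans-2-[3-(benzyloxy)-4-methoxyphenyl]-4-{[3-(benzyloxy)-4-methoxyphenyl]methylidene}-3-(hydroxymethyl)tetrahydrofuran | O1[C@H](c2ccc(OC)c(OCc3ccccc3)c2)[C@@H](CO)/C(=C/c2ccc(OC)c(OCc3ccccc3)c2)C1
A2 | alternative 1 | 2-{[3-(benzyloxy)-4-methoxyphenyl]({3-[3-(benzyloxy)-4-methoxyphenyl]prop-2-yn-1-yl}oxy)methyl}oxirane (epoxide centre left open) | COc1ccc(C#CCO[C@H](c2ccc(OC)c(OCc3ccccc3)c2)C2CO2)cc1OCc1ccccc1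
A3 | alternative 2 | 2,3-trans-2-[3-(benzyloxy)-4-methoxyphenyl]-3-{[(tert-butyldimethylsilyl)oxy]methyl}-2,3-dihydrofuran | O1[C@H](c2ccc(OC)c(OCc3ccccc3)c2)[C@@H](CO[Si](C)(C)C(C)(C)C)C=C1
A4 | alternative 2 | 2-[3-(benzyloxy)-4-methoxyphenyl]-3-{[(tert-butyldimethylsilyl)oxy]methyl}cyclopropane-1-carbaldehyde (aryl trans to both other substituents) | O=C[C@H]1[C@H](c2ccc(OC)c(OCc3ccccc3)c2)[C@H]1CO[Si](C)(C)C(C)(C)C
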